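## The problem

The target, 5,7-dihydroxy-3-(8-hydroxy-2,2-dimethylchroman-6-yl)-4H-chromen-4-one (17), is an isoflavone. Rings A and C form a 5,7-dihydroxychromen-4-one, ring B sits on C3, and ring B is fused through C4' and C5' to a saturated 2,2-dimethylpyran, ring D. The molecule has no stereocentre, so the task is regiochemical and chemoselective; the stereocentres that appear on the way (in 4, 13, 14, 15 and 16) are transient and control nothing. Three placements must come out right: the aryl group on C3 and not C2 of ring C, ring D closed from the C4' oxygen toward C5' and not toward C3', and a free hydroxyl left on C3'. Four phenolic oxygens have to be carried: ring A is phloroglucinol-like and prone to C-alkylation and oxidation, and ring B is a catechol monoether. The chromone C2=C3 bond is opened by hydroxide and can be hydrogenated, and a formyl handle on ring B can be over-reduced. The tertiary alkyl aryl ether of ring D would not survive BBr3 or hot mineral acid, which excludes methyl ethers and points to benzyl ethers removed by hydrogenolysis. The enabling feature lies in ring B: the ring D oxygen on C4' has the oxygen-bearing C3' on one side and C5' on the other, so a group that migrates sigmatropically from this oxygen can end productively only on C5'. C1', para to that oxygen, carries the carbon that becomes C3 of ring C; held as a formyl group, it also makes the C4' hydroxyl the more acidic of the two.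

## Retrosynthesis

**17 to 14.** The O1–C2 bond of ring C is cut and the four phenols are masked as benzyl ethers, giving the open 2-aryl-3-oxopropanal 14. The neighbouring cuts are a C3–C1' cross-coupling and a deoxybenzoin plus a one-carbon unit. The first needs a ring B halide or boronate and the second an arylacetic acid, and either would give up the formyl group that serves ring B in every earlier step. Precursor 14 has no ring C, and ring A is symmetric, so either ortho oxygen can close. The forward reaction must free the phenols (tetraphenol 15), let one ortho hydroxyl add to the formyl group (hemiacetal 16) and dehydrate, without exposing the new C2=C3 bond to hydrogen.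

**14 to 13 to 12.** The aryl group of 14 sits on the carbon between the ketone and the aldehyde. This pattern arises when the aroyl group of the trans-epoxy ketone 13 shifts from the α- to the β-carbon, and 13 comes from chalcone 12 by addition of one oxygen. The alternative is an oxidative 1,2-aryl shift on 12 with a trivalent thallium salt, which reaches the same skeleton but uses a stoichiometric toxic metal; it is kept in reserve. The forward rearrangement needs a β-aryl group able to stabilise a benzylic cation, and the para ring D oxygen of ring B provides that.

**12 to 9 and 11.** The Cα=Cβ bond is cut by a retro-aldol condensation into aldehyde 9 and 1-[2,4,6-tris(benzyloxy)phenyl]ethanone 11, two fragments of similar size that together hold every carbon of the target. Aldehyde 9 cannot enolise and the hindered ketone 11 does not self-condense. Ketone 11 comes from 1-(2,4,6-trihydroxyphenyl)ethanone 10 by exhaustive benzylation; all three hydroxyls must be capped, since a free ortho hydroxyl would divert the later alkaline peroxide step.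

**9 to 8 to 7.** Removing the benzyl group and reintroducing the C3=C4 alkene of the pyran leads to chromene 7. The alkene is saturated first, while the phenol is still free, so that the hydrogenation has no benzyl ether to spare. It is not carried further, because a 2,2-dimethyl-2H-chromene would not tolerate the Lewis acid used later.

**7 to 3.** This is the key cut: the C4–C4a bond of the chromene (C5' to carbon) and, formally, the O1–C2 bond, which is broken and formed again. The precursor is aryl 1,1-dimethylpropargyl ether 3, and the reaction runs through dienone 4, allenyl catechol 5 and quinone methide 6. A Friedel–Crafts prenylation and cyclisation of the catechol would have to choose between three free ring positions on a deactivated arene. The sigmatropic route delivers carbon from O4' to an ortho position only, and only C5' can accept it. Precursor 3 has no ring D and no C–C bond to the side chain. The hydroxyl on C3' is left free, because it cannot reach the allene in 5 and a protecting group would cost two steps.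

**3 to 1 and 2.** The aryl O–CMe2 bond is cut to 3,4-dihydroxybenzaldehyde 1 and 3-chloro-3-methylbut-1-yne 2, both commercial. The forward reaction must alkylate only the hydroxyl para to the formyl group. One equivalent of carbonate ionises that hydroxyl alone, because its phenoxide is conjugated with the aldehyde.

## Roads not taken

**Alternative 1: rhodium-catalysed annulation of a salicylaldehyde with an aryl silyl alkyne.** The cut removes C3–C4 and O1–C2 of ring C at once. In the forward step, salicylaldehyde A2 and alkyne A3 would be joined with [(C5Me5)RhCl2]2 (trivalent rhodium) and Cu(OAc)2 (divalent copper): aldehyde C–H activation, alkyne insertion and C–O bond formation would give 2-silyl isoflavone A1, followed by desilylation and hydrogenolysis.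
- Merits: it is the most convergent way to ring C. It replaces the chalcone, epoxide and rearrangement steps by one catalytic step and avoids both the labile β-ketoaldehyde 14 and the Lewis acid. In step count at ring C it is better than the chosen plan.
- Weak points: aryl alkyl alkynes normally place the aryl group next to oxygen in this annulation, the flavone orientation. The silyl group would have to win that carbon against the aryl group, which is not secured for an electron-rich ring B alkyne. The formyl group of A2 is flanked by two ortho substituents. The C–Si bond may not survive hot copper acetate.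
- Comparison: A3 still needs ring D built on a ring B halide, where the catechol has no para formyl group to direct the O-alkylation, so the problem solved here by the key step returns in a harder form. The chosen plan sets against the shorter ring C assembly an aryl placement fixed by mechanism and steps of classical type only.

**Alternative 2: ring B by Diels–Alder reaction of a pyranyl diene with an ynone.** The cut removes C1'–C2' and C5'–C6' of ring B. Dienyl acetate A5, which already contains ring D, would add but-3-yn-2-one A6, and DDQ in the same flask would aromatise the adduct to aryl ketone A4.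
- Merits: ring D is carried in saturated form, so no hydrogenation and no high-temperature step are needed. The para relation between the ring oxygen and the acyl group follows from the polarity of the enol ether terminus. The acetate and acetyl groups are differentiated handles.
- Weak points: a benzene ring that can be bought with all three substituents in place is built from scratch. A5 is a doubly oxygenated, hydrolysis-prone diene that needs several steps itself. Its two donor groups direct the dienophile in opposite senses, so the regiochemistry is a matter of degree. The methyl ketone of A4 is the wrong handle for an isoflavone and would need an oxidative rearrangement to an arylacetic acid before ring C could be made.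
- Comparison: the alternative is better in avoiding the reduction of a chromene, but it is clearly longer. The chosen plan starts from an arene that already carries the full ring B pattern.

**Alternative 3: ortho-quinone methide and isobutene.** The cut removes the CH2–CH2 bond and the O–CMe2 bond of ring D. Heating ortho-hydroxybenzyl alcohol A8 with excess isobutene A9 in a sealed vessel would generate the quinone methide and trap it in a hetero-Diels–Alder reaction to give A7, which is the same compound as 9.
- Merits: it reaches 9 directly at the right oxidation level with the benzyl group in place, so the hydrogenation and benzylation of the chosen plan are not needed. In redox economy it is the better road.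
- Weak points: isobutene is a gaseous, unactivated 2π partner, and oligomerisation of the quinone methide competes. The formyl group para to the phenol makes the quinone methide harder to generate. A8 needs the catechol benzylated at O3', against its natural preference, and then a hydroxymethylation of a deactivated phenol, so the steps saved after the key step are spent before it.
- Comparison: the chosen plan sets against it a commercial starting material, a regiochemistry that cannot go wrong at the ortho position, and two extra steps that are routine.

Key step: step 2

Assumption: the target is achiral; epoxide 13 is made as the racemic trans isomer, and the stereocentres of 4, 14, 15 and 16 are racemic or labile and disappear when ring C aromatises.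

## Route

Step 1
Reactants: 1 3,4-dihydroxybenzaldehyde; 2 3-chloro-3-methylbut-1-yne
Product: 3 3-hydroxy-4-[(2-methylbut-3-yn-2-yl)oxy]benzaldehyde
Conditions: K2CO3 (1.0 equiv), KI (cat.), DMF, 60 °C, N2
Reagents that add atoms: none
Why: Williamson-type O-alkylation of a phenoxide by a tertiary propargylic chloride; one equivalent of carbonate ionises only the 4-hydroxyl, whose phenoxide is conjugated with the para formyl group, so the ether forms there and the 3-hydroxyl stays free.

Step 2
Reactants: 3 3-hydroxy-4-[(2-methylbut-3-yn-2-yl)oxy]benzaldehyde
Product: 7 8-hydroxy-2,2-dimethyl-2H-chromene-6-carbaldehyde, via allenyl cyclohexadienone 4 (not isolated), via allenyl catechol 5 (not isolated), via ortho-quinone methide 6 (not isolated)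
Conditions: 1,2-dichlorobenzene, 180 °C, Ar
Reagents that add atoms: none
Why: Heating 3 starts an aromatic propargyl Claisen rearrangement, a [3,3]-sigmatropic shift in which the O–CMe2 bond breaks and the alkyne terminus bonds to C5, the only ortho carbon that carries hydrogen, to give dienone 4. Tautomerisation restores the arene as allenyl catechol 5, and a 1,5-hydrogen shift from the adjacent hydroxyl to the central allene carbon gives the Z-configured ortho-quinone methide 6. Ring D then closes by a thermally allowed oxa-6π-electrocyclisation between the carbonyl oxygen and the CMe2 terminus, which re-forms the O–CMe2 bond and the aromatic ring. The closest known reaction type is the thermal conversion of aryl 1,1-dimethylpropargyl ethers, including those of para-hydroxybenzaldehydes, into 2,2-dimethyl-2H-chromenes. No stereocentre is formed. The selectivity needed is ortho regioselectivity, and the substrate secures it: a shift to C3 gives a dienone with no hydrogen to lose, which can only revert, so all material passes through C5. The 3-hydroxyl is meta to the allene in 5 and cannot intercept it, and without base or metal it does not add to the alkyne of 3. The gem-dimethyl group speeds both the shift and the ring closure.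

Step 3
Reactants: 7 8-hydroxy-2,2-dimethyl-2H-chromene-6-carbaldehyde
Product: 8 8-hydroxy-2,2-dimethylchroman-6-carbaldehyde
Conditions: H2 (1 atm), Pd/C, Ph2S (cat.), EtOAc, rt
Reagents that add atoms: none
Why: Heterogeneous catalytic hydrogenation of the cis-disubstituted styrenic alkene; Pd/C moderated with diphenyl sulfide saturates alkenes while leaving aryl aldehydes alone, and no stereocentre is formed.

Step 4
Reactants: 8 8-hydroxy-2,2-dimethylchroman-6-carbaldehyde
Product: 9 8-(benzyloxy)-2,2-dimethylchroman-6-carbaldehyde
Conditions: BnBr, K2CO3, DMF, rt
Reagents that add atoms: benzyl bromide, BrCc1ccccc1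
Why: Williamson ether synthesis on the only hydroxyl of 8; the aldehyde and the ring D ether are inert to carbonate and benzyl bromide.

Step 5
Reactants: 10 1-(2,4,6-trihydroxyphenyl)ethanone
Product: 11 1-[2,4,6-tris(benzyloxy)phenyl]ethanone
Conditions: BnBr (3.3 equiv), K2CO3, DMF, 80 °C
Reagents that add atoms: benzyl bromide, BrCc1ccccc1
Why: Exhaustive Williamson benzylation; the acetyl group lowers the nucleophilicity of the ring carbons so that O-alkylation prevails, and heat in a dipolar solvent is used to reach the two hydrogen-bonded ortho hydroxyls.

Step 6
Reactants: 9 8-(benzyloxy)-2,2-dimethylchroman-6-carbaldehyde; 11 1-[2,4,6-tris(benzyloxy)phenyl]ethanone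
Product: 12 (2E)-3-[8-(benzyloxy)-2,2-dimethylchroman-6-yl]-1-[2,4,6-tris(benzyloxy)phenyl]prop-2-en-1-one
Conditions: KOH, EtOH/THF, rt
Reagents that add atoms: none
Why: Claisen–Schmidt condensation of a non-enolisable aryl aldehyde with a methyl ketone too hindered to self-condense; elimination of hydroxide from the aldol gives the E alkene under thermodynamic control.

Step 7
Reactants: 12 (2E)-3-[8-(benzyloxy)-2,2-dimethylchroman-6-yl]-1-[2,4,6-tris(benzyloxy)phenyl]prop-2-en-1-one
Product: 13 rac-{(2S,3R)-3-[8-(benzyloxy)-2,2-dimethylchroman-6-yl]oxiran-2-yl}[2,4,6-tris(benzyloxy)phenyl]methanone (trans-epoxide)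
Conditions: 30% aq H2O2, NaOH, MeOH/THF, 0 °C to rt
Reagents that add atoms: hydrogen peroxide, OO
Why: Weitz–Scheffer nucleophilic epoxidation: hydroperoxide adds in conjugate fashion and the enolate closes onto oxygen, which gives the trans epoxide as a racemate from the E enone. Both new stereocentres are erased in steps 8 and 9, and with no free ortho hydroxyl an Algar–Flynn–Oyamada cyclisation cannot occur.

Step 8
Reactants: 13 rac-{(2S,3R)-3-[8-(benzyloxy)-2,2-dimethylchroman-6-yl]oxiran-2-yl}[2,4,6-tris(benzyloxy)phenyl]methanone
Product: 14 2-[8-(benzyloxy)-2,2-dimethylchroman-6-yl]-3-oxo-3-[2,4,6-tris(benzyloxy)phenyl]propanal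
Conditions: BF3·OEt2 (substoichiometric), CH2Cl2, 0 °C, brief
Reagents that add atoms: none
Why: Meinwald-type rearrangement of an α,β-epoxy ketone with a 1,2-aroyl shift: the Lewis acid opens the epoxide at the benzylic carbon, whose cation is stabilised by the para ring D oxygen, and the aroyl group migrates to it to leave the formyl group. The new centre is enolisable and of no consequence, and low temperature and a short contact time spare the benzyl ethers.

Step 9
Reactants: 14 2-[8-(benzyloxy)-2,2-dimethylchroman-6-yl]-3-oxo-3-[2,4,6-tris(benzyloxy)phenyl]propanal
Product: 17 5,7-dihydroxy-3-(8-hydroxy-2,2-dimethylchroman-6-yl)-4H-chromen-4-one, via tetraphenol ketoaldehyde 15 (not isolated), via 2-hydroxyisoflavanone 16 (not isolated)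
Conditions: H2 (1 atm), Pd/C, EtOAc/MeOH, rt; filter; then HCl (cat.), MeOH, 50 °C
Reagents that add atoms: none
Why: Hydrogenolysis cleaves the four aryl benzyl ethers, and one of the two equivalent ortho hydroxyls of ring A adds to the formyl group to give hemiacetal 16. After the catalyst is filtered off, acid-catalysed dehydration forms the chromone, so the C2=C3 bond never meets hydrogen.

## Compound list

1 | 3,4-dihydroxybenzaldehyde | O=Cc1ccc(O)c(O)c1 | starting material
2 | 3-chloro-3-methylbut-1-yne | C#CC(C)(C)Cl | starting material
3 | 3-hydroxy-4-[(2-methylbut-3-yn-2-yl)oxy]benzaldehyde | O=Cc1ccc(OC(C)(C)C#C)c(O)c1 | intermediate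
4 | 5-hydroxy-3-(3-methylbuta-1,2-dien-1-yl)-4-oxocyclohexa-1,5-diene-1-carbaldehyde (racemic) | O=CC1=CC(C=C=C(C)C)C(=O)C(O)=C1 | intermediate (not isolated)
5 | 3,4-dihydroxy-5-(3-methylbuta-1,2-dien-1-yl)benzaldehyde | O=Cc1cc(O)c(O)c(C=C=C(C)C)c1 | intermediate (not isolated)
6 | (3Z)-5-hydroxy-3-(3-methylbut-2-en-1-ylidene)-4-oxocyclohexa-1,5-diene-1-carbaldehyde | O=CC1=C/C(=C/C=C(C)C)C(=O)C(O)=C1 | intermediate (not isolated)
7 | 8-hydroxy-2,2-dimethyl-2H-chromene-6-carbaldehyde | O=Cc1cc(O)c2OC(C)(C)C=Cc2c1 | intermediate
8 | 8-hydroxy-2,2-dimethylchroman-6-carbaldehyde | O=Cc1cc(O)c2OC(C)(C)CCc2c1 | intermediate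
9 | 8-(benzyloxy)-2,2-dimethylchroman-6-carbaldehyde | O=Cc1cc(OCc3ccccc3)c2OC(C)(C)CCc2c1 | intermediate
10 | 1-(2,4,6-trihydroxyphenyl)ethanone | CC(=O)c1c(O)cc(O)cc1O | starting material
11 | 1-[2,4,6-tris(benzyloxy)phenyl]ethanone | CC(=O)c1c(OCc2ccccc2)cc(OCc2ccccc2)cc1OCc1ccccc1 | intermediate
12 | (2E)-3-[8-(benzyloxy)-2,2-dimethylchroman-6-yl]-1-[2,4,6-tris(benzyloxy)phenyl]prop-2-en-1-one | O=C(/C=C/c1cc(OCc2ccccc2)c2OC(C)(C)CCc2c1)c1c(OCc2ccccc2)cc(OCc2ccccc2)cc1OCc1ccccc1 | intermediate
13 | rac-{(2S,3R)-3-[8-(benzyloxy)-2,2-dimethylchroman-6-yl]oxiran-2-yl}[2,4,6-tris(benzyloxy)phenyl]methanone (trans; one enantiomer drawn) | O=C([C@H]1O[C@@H]1c1cc(OCc2ccccc2)c2OC(C)(C)CCc2c1)c1c(OCc2ccccc2)cc(OCc2ccccc2)cc1OCc1ccccc1 | intermediate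
14 | 2-[8-(benzyloxy)-2,2-dimethylchroman-6-yl]-3-oxo-3-[2,4,6-tris(benzyloxy)phenyl]propanal (racemic, enolisable) | O=CC(c1cc(OCc2ccccc2)c2OC(C)(C)CCc2c1)C(=O)c1c(OCc2ccccc2)cc(OCc2ccccc2)cc1OCc1ccccc1 | intermediate
15 | 2-(8-hydroxy-2,2-dimethylchroman-6-yl)-3-oxo-3-(2,4,6-trihydroxyphenyl)propanal (racemic, enolisable) | O=CC(c1cc(O)c2OC(C)(C)CCc2c1)C(=O)c1c(O)cc(O)cc1O | intermediate (not isolated)
16 | 2,5,7-trihydroxy-3-(8-hydroxy-2,2-dimethylchroman-6-yl)chroman-4-one (mixture of stereoisomers) | OC1Oc2cc(O)cc(O)c2C(=O)C1c1cc(O)c2OC(C)(C)CCc2c1 | intermediate (not isolated)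
17 | 5,7-dihydroxy-3-(8-hydroxy-2,2-dimethylchroman-6-yl)-4H-chromen-4-one | CC1(C)CCc2cc(-c3coc4cc(O)cc(O)c4c3=O)cc(O)c2O1 | target

## Step count and risks

Total step count: 9. Longest linear sequence: 8 (steps 1, 2, 3, 4, 6, 7, 8, 9); step 5 is a one-step side branch.

**Step 2 (key step).** The neighbouring free hydroxyl may add across the alkyne before the sigmatropic shift, and the electron-rich phenol may degrade by oxidation at 180 °C. The formyl group also slows the shift, which lengthens the exposure. The fallback sets out from 3 and replaces the propargyl cascade by an allyl Claisen rearrangement and a separate ring closure. Semihydrogenation of the alkyne over Pd/CaCO3 poisoned with Pb(OAc)2 and quinoline (Lindlar catalyst) gives 3-hydroxy-4-[(2-methylbut-3-en-2-yl)oxy]benzaldehyde F1. Its aromatic Claisen rearrangement in toluene at about 110 °C, again possible only toward C5, gives 3,4-dihydroxy-5-(3-methylbut-2-en-1-yl)benzaldehyde F2. Acid (Amberlyst 15 resin in CH2Cl2) then adds the adjacent 4-hydroxyl to the prenyl alkene in the Markovnikov sense and closes the chroman. The fallback comes back to the route at 8, so 7 and step 3 are bypassed.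

**Step 1.** Site selectivity may be lost by alkylation at O3 or at both oxygens, and the remaining phenoxide may close onto the alkyne under the basic conditions. The fallback sets out from 1 and reverses the order of differentiation. The dianion of 1 (NaH, 2 equiv, DMSO) is treated with one equivalent of benzyl bromide; it reacts at the non-conjugated and therefore more nucleophilic 3-oxide to give 3-(benzyloxy)-4-hydroxybenzaldehyde F3. The single remaining hydroxyl is alkylated with 2 (K2CO3, KI, DMF) to give 3-(benzyloxy)-4-[(2-methylbut-3-yn-2-yl)oxy]benzaldehyde F4. Heating as in step 2 gives 8-(benzyloxy)-2,2-dimethyl-2H-chromene-6-carbaldehyde F5. Hydrogenation over Pd/C then saturates the alkene and removes the temporary benzyl group in one operation. The fallback comes back to the route at 8.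

**Step 8.** The benzyl ether ortho to the ketone may be lost, followed by ring closure onto the opened epoxide. Fluoride may be captured at the benzylic cation, and the β-ketoaldehyde may deformylate during work-up. The fallback sets out from 12 and reaches the same skeleton by aryl instead of aroyl migration. Tl(NO3)3 (trivalent thallium) in MeOH/HC(OMe)3 effects oxythallation of the enone and a 1,2-shift of the electron-rich ring B aryl group. The product is 2-[8-(benzyloxy)-2,2-dimethylchroman-6-yl]-3,3-dimethoxy-1-[2,4,6-tris(benzyloxy)phenyl]propan-1-one F6, and mild aqueous acid (HCl, THF) hydrolyses the acetal. The fallback comes back to the route at 14, so 13 is bypassed.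

**Step 9.** The enolised formyl group may be reduced before the ring closes, the two hindered ortho ethers may be cleaved incompletely, and C2=C3 may be reduced if any catalyst passes into the acid stage. The fallback sets out from 14 and closes ring C before any hydrogen is used. BCl3 in CH2Cl2 at −78 °C cleaves, under chelation by the ketone, one of the two equivalent ortho benzyl ethers. The resulting 2-[8-(benzyloxy)-2,2-dimethylchroman-6-yl]-3-[2,4-bis(benzyloxy)-6-hydroxyphenyl]-3-oxopropanal F7 closes onto the formyl group and loses water on acidic work-up to give 5,7-bis(benzyloxy)-3-[8-(benzyloxy)-2,2-dimethylchroman-6-yl]-4H-chromen-4-one F8. Hydrogenolysis of this robust tribenzyl isoflavone (H2, Pd/C, EtOAc, rt) removes the remaining three benzyl groups. The fallback comes back to the route at 17.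

## Further compounds

F1 | step 2 | 3-hydroxy-4-[(2-methylbut-3-en-2-yl)oxy]benzaldehyde | O=Cc1ccc(OC(C)(C)C=C)c(O)c1
F2 | step 2 | 3,4-dihydroxy-5-(3-methylbut-2-en-1-yl)benzaldehyde | O=Cc1cc(O)c(O)c(CC=C(C)C)c1
F3 | step 1 | 3-(benzyloxy)-4-hydroxybenzaldehyde | O=Cc1ccc(O)c(OCc2ccccc2)c1
F4 | step 1 | 3-(benzyloxy)-4-[(2-methylbut-3-yn-2-yl)oxy]benzaldehyde | O=Cc1ccc(OC(C)(C)C#C)c(OCc2ccccc2)c1
F5 | step 1 | 8-(benzyloxy)-2,2-dimethyl-2H-chromene-6-carbaldehyde | O=Cc1cc(OCc3ccccc3)c2OC(C)(C)C=Cc2c1
F6 | step 8 | 2-[8-(benzyloxy)-2,2-dimethylchroman-6-yl]-3,3-dimethoxy-1-[2,4,6-tris(benzyloxy)phenyl]propan-1-one | COC(OC)C(c1cc(OCc2ccccc2)c2OC(C)(C)CCc2c1)C(=O)c1c(OCc2ccccc2)cc(OCc2ccccc2)cc1OCc1ccccc1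
F7 | step 9 | 2-[8-(benzyloxy)-2,2-dimethylchroman-6-yl]-3-[2,4-bis(benzyloxy)-6-hydroxyphenyl]-3-oxopropanal | O=CC(c1cc(OCc2ccccc2)c2OC(C)(C)CCc2c1)C(=O)c1c(O)cc(OCc2ccccc2)cc1OCc1ccccc1
F8 | step 9 | 5,7-bis(benzyloxy)-3-[8-(benzyloxy)-2,2-dimethylchroman-6-yl]-4H-chromen-4-one | O=c1c(-c2cc(OCc3ccccc3)c3OC(C)(C)CCc3c2)coc2cc(OCc3ccccc3)cc(OCc3ccccc3)c12
A1 | alternative 1 | 5,7-bis(benzyloxy)-3-[8-(benzyloxy)-2,2-dimethylchroman-6-yl]-2-(trimethylsilyl)chromen-4-one | C[Si](C)(C)c1oc2cc(OCc3ccccc3)cc(OCc3ccccc3)c2c(=O)c1-c1cc(OCc2ccccc2)c2OC(C)(C)CCc2c1
A2 | alternative 1 | 2,4-bis(benzyloxy)-6-hydroxybenzaldehyde | O=Cc1c(O)cc(OCc2ccccc2)cc1OCc1ccccc1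
A3 | alternative 1 | {[8-(benzyloxy)-2,2-dimethylchroman-6-yl]ethynyl}(trimethyl)silane | C[Si](C)(C)C#Cc1cc(OCc2ccccc2)c2OC(C)(C)CCc2c1
A4 | alternative 2 | 6-acetyl-2,2-dimethylchroman-8-yl acetate | CC(=O)Oc1cc(C(C)=O)cc2c1OC(C)(C)CC2
A5 | alternative 2 | 1-(6,6-dimethyl-5,6-dihydro-4H-pyran-2-yl)ethenyl acetate | C=C(OC(C)=O)C1=CCCC(C)(C)O1
A6 | alternative 2 | but-3-yn-2-one | CC(=O)C#C
A7 | alternative 3 | 8-(benzyloxy)-2,2-dimethylchroman-6-carbaldehyde | O=Cc1cc(OCc3ccccc3)c2OC(C)(C)CCc2c1
A8 | alternative 3 | 3-(benzyloxy)-4-hydroxy-5-(hydroxymethyl)benzaldehyde | O=Cc1cc(CO)c(O)c(OCc2ccccc2)c1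
A9 | alternative 3 | 2-methylprop-1-ene (isobutene) | CC(C)=C
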